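Friday's run and Wednesday's run, each with 50 µM of free catalyst, ended at 15.0 h with uncatalysed product at 1.71 and 1.46 times the target and side product together.

| flask | starting material | second substrate | free catalyst | remark | time |
|---|---|---|---|---|---|
| Friday's | 0.025 M | 0.050 M | 50 µM | run made earlier |  |
| Wednesday's | 0.10 M | 0.050 M | 50 µM | run made earlier |  |
| Monday's | 0.050 M | 0.050 M | 100 µM | run made earlier |  |
| maple | 0.050 M | 0.0500 M | 50 µM |  | 25 h |
| birch | 0.050 M | 0.0500 M | 50 µM |  | 50 h |
| elm | 0.050 M | 0.0500 M | 50 µM |  | 100 h |

| run | time / h | starting material / % | uncatalysed product / % | side product / % | target / % |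
|---|---|---|---|---|---|
| Friday's | 2.00 | 50.3 | 31.3 | 1.6 | 15.5 |
| Friday's | 5.00 | 17.2 | 52.1 | 4.6 | 26.3 |
| Friday's | 10.0 | 2.5 | 61.0 | 5.8 | 30.5 |
| Friday's | 15.0 | 0.5 | 62.5 | 6.0 | 30.6 |
| Wednesday's | 2.00 | 49.2 | 31.4 | 5.8 | 12.8 |
| Wednesday's | 5.00 | 15.2 | 50.9 | 14.5 | 19.8 |
| Wednesday's | 10.0 | 2.1 | 58.5 | 18.0 | 21.5 |
| Wednesday's | 15.0 | 0.6 | 59.6 | 18.8 | 21.9 |
| Monday's | 1.33 | 54.0 | 22.5 | 3.2 | 20.9 |
| Monday's | 3.00 | 22.9 | 35.6 | 8.2 | 33.3 |
| Monday's | 6.00 | 4.6 | 43.2 | 11.5 | 41.1 |
| Monday's | 15.0 | 0 | 44.9 | 12.4 | 42.9 |

(scatter of a reading: 0.3 percentage points)

- percent here means starting material units held: one side product counts as two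
- the numbers in the tables scatter with a standard deviation of 0.3 percentage points

- which of these there is most of at the end, counted by the starting material in it, maple (side product / uncatalysed product / starting material / target)
- which of these there is most of at the end, counted by the starting material in it, birch (side product / uncatalysed product / starting material / target)
- which of these there is most of at the end, counted by the starting material in it, elm (side product / uncatalysed product / starting material / target)
- final amount of the leader among these, as a percentage of the starting material charged, in maple
- final amount of the leader among these, as a percentage of the starting material charged, in birch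
- final amount of the leader among these, as a percentage of the starting material charged, in elm

For whoever takes over the bench: the 0.050 M of starting material in maple, birch and elm lies a factor 2.00 above Friday's charge and a factor 2.00 below Wednesday's, so on a logarithmic axis these flasks stand midway. The mean of the two logarithms then gives the uncatalysed odds, meaning uncatalysed product over target plus side product at the end (a selectivity factor between the routes), as 1.58. Monday's run, with twice the catalyst, ended at 0.812, and the flasks' odds are twice that, a logarithmic slope of 0.962 in size, so the odds go inversely with catalyst. The catalyst charge is not to be altered at the bench, since Monday's larger charge gave the lower odds. With odds above one, uncatalysed product leads, at 61.3 %. Friday's starting material fell a power of ten every 6.14 h, so at that pace maple's 25 h span 4.07 powers, and about 0.00848 % remains there.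

The forecast also names uncatalysed product in each flask, at 61.5 % (60.3 % to 62.7 %) in maple and 61.5 % (59 % to 63 %) in elm, on the ground “Once starting material is gone nothing changes”; it stands 0.20 points above the reckoning here.

Maple, birch and elm end at 61.3 %, 61.3 % and 61.3 % of uncatalysed product, and maple left ten times as long holds 61.3 %. The final amounts in maple give odds of 1.59, beside the 1.58 taken from the two earlier runs.

    starting material + free catalyst ⇌ catalyst intermediate A (K = 7.30 M⁻¹, k = 3600 M⁻¹ h⁻¹)
    catalyst intermediate A → free catalyst + target (k = 2900 h⁻¹)
    second substrate + free catalyst ⇌ catalyst intermediate B (K = 13.0 M⁻¹, k = 6100 M⁻¹ h⁻¹)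
    catalyst intermediate B → free catalyst + second product (k = 390 h⁻¹)
    starting material → uncatalysed product (k = 0.220 h⁻¹)
    starting material + target → side product (k = 2.90 M⁻¹ h⁻¹)

The neighbour of birch with 2.0 × 10⁻⁵ M of free catalyst takes the odds, inversely with catalyst, to 3.95, which is a share of 79.8 %; the computed flask ends at 79.7 %.

The runs are calculated with constants of no real substance, and the scatter is random.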